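Start from the slowness of the south-west run, where L gains just 6 percentage points between 4.00 h and 10.0 h, while the east run, with less J, has reached 100% of L by 3.00 h.

common to all: D 20 mM; X 2.6 µM

| flask | J | remark |
|---|---|---|
| east | 0.65 µM | run made earlier |
| south-west | 2.6 µM | run made earlier |
| flask | 1.3 µM |  |

- east (time / h: L / %, D / %): 1.33: 84, 14; 3.00: 100, 1; 6.00: 98, 0; 10.0: 98, 1
- south-west (time / h: L / %, D / %): 0.833: 22, 79; 2.00: 29, 71; 4.00: 33, 68; 10.0: 39, 59

(readings scatter by 1.5 percentage points)

* apparent order in X when 30% of the D are converted (percent change of the rate of making L for one percent more X charged)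

- the numbers in the tables scatter with a standard deviation of 1.5 percentage points
- no earlier run changes the charge of X; that part of a forecast is a guess

Read the rates first. From its first reading of D, the east run gives a pseudo-first-order constant of 1.48 h⁻¹. Between its first two readings, the south-west run gives 0.0915 h⁻¹, smaller by a factor of 16.2. Take this as one J removing one X for good.

For the flask, keep 50.0% as the surplus share, the part of the charged X above the charged J, (cX − cJ)/cX. The east run has 75.0%. Scale by the shares: the flask's D constant, as a rough estimate for the early run, is 0.986 h⁻¹ once J is used up.

Now ask how the slowing drifts. At equal charges the rate falls as one over time, so the south-west constant, read near 1.42 h, puts J's loss in the flask at 7.60 h⁻¹, faster than D's. Conversion of 30% then takes 0.362 h, and J is down to about 6.39% of its charge. At that conversion cD is fixed, so the rate follows the surplus, and one percent more X raises it by 2.00 percent. Commit to that order.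

The forecast gave 1.98, reasoning that “J is essentially gone”.

The flask gives 1.9, against the reckoned 2.00.

    D + X → L + X, rate k1*[D]*[X]/(1 + ([D]/Km1)) (11.0 mM, k = 380 M⁻¹ s⁻¹)
    X + J → Q (k = 1500 M⁻¹ s⁻¹)

While J lasted, the step from X + J to Q ran beside the step from D to L: at 0.800 h the flask held J at 0.182% of its charge, and X at 50.1% of the catalyst, the surplus share of 50.0%, with Q at 49.9%. The step from D to L then ran on with X at 50.0% of the catalyst at 1.84 h, and D stood at 0.418% at 4.00 h. The south-west run has a surplus share of 0%, and D still read 59% at 10.0 h.

The readings were generated by integration from invented constants, noise included.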